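**Retrosynthetic overview**
1. Target 26 ⇐ TBS-oxocane 24 (silyl-to-acetyl swap) ⇐ oxolane 22 by a dichlorinative ring expansion: Cl+ on the 6Z-alkene, capture by the ring oxygen to a bicyclic oxonium ion (O+ on C6/C9/C12), chloride opening at C9. This one step makes the 8-ring, both C–Cl bonds and C6, C7, C9.
2. Oxolane 22 ⇐ linear C15 enyne 20 by a cis-selective, debenzylative bromoetherification (Br+ on the 12E-alkene; sets C12, C13).
3. 20 ⇐ lactol-aldehyde 9 by two olefinations: Z-Wittig with a C1–C6 ylide, then E-selective Takai–Utimoto with EtCHI2.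
4. 9 ⇐ ozonolysis of desymmetrised meso cis-cyclohex-4-ene-1,2-diol (C9 and C10 from a catalytic enantioselective silylation).
5. Ring order: oxolane (O–C9/C12) first, then the oxocane (O–C6/C12) by expansion of that oxolane.

Assumption: the presumed biosynthesis is taken as the Laurencia halonium/oxonium pathway (Br+-induced etherification of a linear C15 enyne, then a bicyclic oxonium ion opened by chloride); compounds 1, 3, 6, 12, 13, 18 and all named reagents are purchased.

Locants C1–C15 follow the natural-product chain (C1≡C2, C3=C4, ring O between C6 and C12). TBS = tert-butyldimethylsilyl, DCB = 2,6-dichlorobenzyl, TBCO = 2,4,4,6-tetrabromocyclohexa-2,5-dienone, CDSC = chlorodiethylsulfonium hexachloroantimonate.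

**Step 1**
Reactants: 1 (E)-pent-2-en-4-yn-1-ol
Product: 2 (E)-5-bromopent-3-en-1-yne
Conditions: PBr3 (0.4 equiv), pyridine (cat.), Et2O, −20 → 0 °C
Reagents that add atoms: phosphorus tribromide BrP(Br)Br
Why: SN2 bromination of a primary allylic alcohol through its phosphite ester; the E-alkene and alkyne are untouched and no stereocentre is involved.

**Step 2**
Reactants: 3 methyltriphenylphosphonium bromide; 2 (E)-5-bromopent-3-en-1-yne
Product: 5 [(3E)-hex-3-en-5-yn-1-yl]triphenylphosphonium bromide, via methylenetriphenylphosphorane 4 (not isolated)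
Conditions: 3, n-BuLi, THF, −78 → 0 °C; then added slowly to 2 (1.5 equiv), THF, −78 °C → rt; salt filtered
Reagents that add atoms: none
Why: C-alkylation of a non-stabilised ylide by a reactive primary allylic bromide (ylide alkylation) gives the one-carbon-homologated salt; inverse addition to excess bromide suppresses transylidation and double alkylation.

**Step 3**
Reactants: 6 cyclohexa-1,4-diene
Product: 7 cis-cyclohex-4-ene-1,2-diol
Conditions: OsO4 (0.5 mol%), NMO (1 equiv), 6 (3 equiv), acetone/H2O, 0 °C → rt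
Reagents that add atoms: osmium tetroxide O=[Os](=O)(=O)=O (catalytic oxygen carrier); N-methylmorpholine N-oxide C[N+]1([O-])CCOCC1; water O
Why: Catalytic OsO4/NMO syn-dihydroxylation gives the meso cis-diol (C9/C10 erythro relationship); excess diene limits over-oxidation to the tetraol.

**Step 4**
Reactants: 7 cis-cyclohex-4-ene-1,2-diol
Product: 8 (1R,2S)-2-(TBSO)cyclohex-4-en-1-ol
Conditions: TBSCl (2 equiv), DIPEA, amino-acid-derived N-methylimidazole silylation catalyst (30 mol%, the antipode that silylates the pro-S carbinol oxygen), THF, −40 °C, 72 h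
Reagents that add atoms: tert-butyldimethylsilyl chloride CC(C)(C)[Si](C)(C)Cl
Why: Catalytic enantioselective silylation (desymmetrisation of a meso-1,2-diol, Hoveyda–Snapper type) differentiates the enantiotopic hydroxyls, fixing C9 (R, free OH) and C10 (S, OTBS) and leaving the oxygens chemically distinct.

**Step 5**
Reactants: 8 (1R,2S)-2-(TBSO)cyclohex-4-en-1-ol
Product: 9 2-[(2R,3S)-3-(TBSO)-5-hydroxyoxolan-2-yl]acetaldehyde (anomers)
Conditions: O3, CH2Cl2, −78 °C; then Me2S, −78 °C → rt; used crude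
Reagents that add atoms: ozone [O-][O+]=O
Why: Ozonolysis with reductive work-up gives the dialdehyde, whose C12 aldehyde is trapped by the free C9–OH as a five-membered lactol while C7 stays a free aldehyde, so the two termini are differentiated; the silyl ether survives and C9/C10 are untouched.

**Step 6**
Reactants: 9 lactol-aldehyde; 5 [(3E)-hex-3-en-5-yn-1-yl]triphenylphosphonium bromide
Product: 11 (4S,5R)-4-(TBSO)-5-[(2Z,5E)-octa-2,5-dien-7-yn-1-yl]oxolan-2-ol (anomers), via phosphonium ylide 10 (not isolated)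
Conditions: 5 (2.3 equiv), NaHMDS (2.2 equiv), THF, −78 °C; then 9, −78 °C, 1 h; AcOH quench at −78 °C
Reagents that add atoms: none
Why: Salt-free Wittig reaction of a non-stabilised ylide gives the 6Z-alkene through the kinetic cis-oxaphosphetane; only the free aldehyde reacts at −78 °C because the lactol (deprotonated by a sacrificial equivalent of ylide) stays ring-closed, and the ylide is too weak a base to deprotonate the alkyne appreciably.

**Step 7**
Reactants: 12 diiodomethane; 13 iodoethane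
Product: 15 1,1-diiodopropane, via diiodomethylsodium 14 (not isolated)
Conditions: NaHMDS, THF/Et2O, −78 °C, dark; then 13, −78 °C → rt
Reagents that add atoms: none
Why: Deprotonation of CH2I2 and SN2 alkylation of the diiodomethyl anion with a primary iodide (gem-diiodoalkane synthesis).

**Step 8**
Reactants: 11 lactol; 15 1,1-diiodopropane
Product: 17 (3E,6Z,9R,10S,12E)-10-(TBSO)pentadeca-3,6,12-trien-1-yn-9-ol, via gem-dichromium reagent 16 (not isolated)
Conditions: CrCl2 (8 equiv), 15 (2 equiv), THF/DMF, 0 °C → rt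
Reagents that add atoms: none
Why: Takai–Utimoto alkylidenation: the non-basic gem-dichromium reagent adds to the open hydroxy-aldehyde tautomer of the lactol and eliminates to the 12E-alkene; no alkoxide base is present, so the TBS group does not migrate to the liberated C9–OH, and the 6Z-alkene and enyne are inert to Cr(II).

**Step 9**
Reactants: 18 (2,6-dichlorophenyl)methanol
Product: 19 2,6-dichlorobenzyl 2,2,2-trichloroacetimidate
Conditions: Cl3CCN (1.5 equiv), DBU (10 mol%), CH2Cl2, 0 °C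
Reagents that add atoms: trichloroacetonitrile N#CC(Cl)(Cl)Cl
Why: Base-catalysed addition of the alcohol to the nitrile (trichloroacetimidate formation).

**Step 10**
Reactants: 17 dienynol; 19 2,6-dichlorobenzyl 2,2,2-trichloroacetimidate
Product: 20 (3E,6Z,9R,10S,12E)-9-(DCB-oxy)-10-(TBSO)pentadeca-3,6,12-trien-1-yne
Conditions: 19 (2 equiv), TfOH (5 mol%), CH2Cl2/cyclohexane, 0 °C → rt
Reagents that add atoms: none
Why: Acid-catalysed trichloroacetimidate O-benzylation puts the bulky DCB group on O9 without forming an alkoxide (no 1,2-silyl migration); stereocentres are untouched.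

**Step 11**
Reactants: 20 DCB ether
Product: 22 (2R,3S,5R)-5-[(1S)-1-bromopropyl]-3-(TBSO)-2-[(2Z,5E)-octa-2,5-dien-7-yn-1-yl]oxolane, via O-benzyloxonium ion 21 (not isolated)
Conditions: TBCO (1.2 equiv), CH2Cl2, −78 → −20 °C, dark
Reagents that add atoms: 2,4,4,6-tetrabromocyclohexa-2,5-dienone BrC1=CC(Br)(Br)C=C(Br)C1=O
Why: Rychnovsky–Bartlett dealkylative haloetherification: the ether oxygen opens the 12,13-bromonium ion 5-exo with anti addition (12E gives 12R,13S), and the reversibly formed oxonium ion is debenzylated from the isomer in which the O-DCB group is trans to both flanking substituents, giving the 2,5-cis oxolane with OTBS trans (the muscarine pattern); 5-exo capture beats 5-endo capture at the 6Z-alkene, and the OTBS oxygen and the enyne are poor nucleophiles.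

**Step 12**
Reactants: 22 bromo-oxolane
Product: 24 (2S,3S,5S,6S,8R)-8-[(1S)-1-bromopropyl]-3,5-dichloro-2-[(2E)-pent-2-en-4-yn-1-yl]-6-(TBSO)oxocane, via bicyclic oxonium ion 23 (not isolated)
Conditions: CDSC (1.2 equiv), CH2Cl2/MeNO2 (4:1), −78 → −40 °C; aq. NaHCO3/Na2S2O3 quench
Reagents that add atoms: chlorodiethylsulfonium hexachloroantimonate CC[S+](Cl)CC.Cl[Sb-](Cl)(Cl)(Cl)(Cl)Cl
Why: Proposed new method: Et2SCl+ delivers Cl+ to the only isolated alkene (6Z; the conjugated enyne is much less nucleophilic), and because SbCl6− is a poor nucleophile the ring oxygen captures C6 anti (5-endo) on the convex face, placing C5 and Cl exo in the cis-fused 1-oxoniabicyclo[3.3.0]octane 23 (sets 6S,7S; the concave face is blocked by the endo C12 side chain); chloride released from SbCl6− then opens 23 by SN2 at the ring-fusion carbon C9 with inversion (9R → 9S), C6 and C12 being deactivated by their vicinal halogens and the non-participating OTBS avoiding the neighbouring-group opening an ester at C10 would cause; closest known reaction type is the BDSB ring-expanding bromoetherification of 2-(alk-2-enyl)tetrahydrofurans through the same oxonium topology (there opened by an internal carbonate), together with halide opening of Laurencia-type oxonium ions.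

**Step 13**
Reactants: 24 TBS-oxocane
Product: 26 (2S,3S,5S,6S,8R)-8-[(1S)-1-bromopropyl]-3,5-dichloro-2-[(2E)-pent-2-en-4-yn-1-yl]oxocan-6-yl acetate (CNP0251465.1), via C10 alcohol 25 (not isolated)
Conditions: HF·pyridine, pyridine/THF, 0 °C → rt; then Ac2O, DMAP, rt (one pot)
Reagents that add atoms: acetic anhydride CC(=O)OC(C)=O
Why: Fluoride desilylation under buffered, non-basic conditions (no E2 of the secondary halides) followed by DMAP-catalysed acetylation of the C10 alcohol with retention; no stereocentre changes.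

**Compound list**
1 | (E)-pent-2-en-4-yn-1-ol | C#C/C=C/CO | starting material
2 | (E)-5-bromopent-3-en-1-yne | C#C/C=C/CBr | intermediate
3 | methyltriphenylphosphonium bromide | C[P+](c1ccccc1)(c1ccccc1)c1ccccc1.[Br-] | starting material
4 | methylenetriphenylphosphorane (in situ) | C=P(c1ccccc1)(c1ccccc1)c1ccccc1 | intermediate
5 | [(3E)-hex-3-en-5-yn-1-yl]triphenylphosphonium bromide | C#C/C=C/CC[P+](c1ccccc1)(c1ccccc1)c1ccccc1.[Br-] | intermediate
6 | cyclohexa-1,4-diene | C1=CCC=CC1 | starting material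
7 | cis-cyclohex-4-ene-1,2-diol (meso) | O[C@@H]1CC=CC[C@@H]1O | intermediate
8 | (1R,2S)-2-(TBSO)cyclohex-4-en-1-ol | O[C@@H]1CC=CC[C@@H]1O[Si](C)(C)C(C)(C)C | intermediate
9 | 2-[(2R,3S)-3-(TBSO)-5-hydroxyoxolan-2-yl]acetaldehyde (anomers) | O=CC[C@H]1OC(O)C[C@@H]1O[Si](C)(C)C(C)(C)C | intermediate
10 | [(3E)-hex-3-en-5-yn-1-ylidene]triphenylphosphorane (in situ) | C#C/C=C/CC=P(c1ccccc1)(c1ccccc1)c1ccccc1 | intermediate
11 | (4S,5R)-4-(TBSO)-5-[(2Z,5E)-octa-2,5-dien-7-yn-1-yl]oxolan-2-ol (anomers) | C#C/C=C/C/C=C\C[C@H]1OC(O)C[C@@H]1O[Si](C)(C)C(C)(C)C | intermediate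
12 | diiodomethane | ICI | starting material
13 | iodoethane | CCI | starting material
14 | diiodomethylsodium (in situ) | [Na+].[CH-](I)I | intermediate
15 | 1,1-diiodopropane | CCC(I)I | intermediate
16 | 1,1-bis(dichlorochromio)propane (in situ) | CCC([Cr](Cl)Cl)[Cr](Cl)Cl | intermediate
17 | (3E,6Z,9R,10S,12E)-10-(TBSO)pentadeca-3,6,12-trien-1-yn-9-ol | C#C/C=C/C/C=C\C[C@@H](O)[C@@H](O[Si](C)(C)C(C)(C)C)C/C=C/CC | intermediate
18 | (2,6-dichlorophenyl)methanol | OCc1c(Cl)cccc1Cl | starting material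
19 | 2,6-dichlorobenzyl 2,2,2-trichloroacetimidate | N=C(OCc1c(Cl)cccc1Cl)C(Cl)(Cl)Cl | intermediate
20 | (3E,6Z,9R,10S,12E)-9-(DCB-oxy)-10-(TBSO)pentadeca-3,6,12-trien-1-yne | C#C/C=C/C/C=C\C[C@@H](OCc1c(Cl)cccc1Cl)[C@@H](O[Si](C)(C)C(C)(C)C)C/C=C/CC | intermediate
21 | O-(2,6-dichlorobenzyl)oxolanium 2,4,6-tribromophenoxide of 22 (in situ) | C#C/C=C/C/C=C\C[C@H]1[O+](Cc2c(Cl)cccc2Cl)[C@@H]([C@@H](Br)CC)C[C@@H]1O[Si](C)(C)C(C)(C)C.[O-]c1c(Br)cc(Br)cc1Br | intermediate
22 | (2R,3S,5R)-5-[(1S)-1-bromopropyl]-3-(TBSO)-2-[(2Z,5E)-octa-2,5-dien-7-yn-1-yl]oxolane | C#C/C=C/C/C=C\C[C@H]1O[C@@H]([C@@H](Br)CC)C[C@@H]1O[Si](C)(C)C(C)(C)C | intermediate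
23 | cis-fused 1-oxoniabicyclo[3.3.0]octane hexachloroantimonate, O+ on C6/C9/C12 (6S,7S,9R,10S,12R,13S; in situ) | C#C/C=C/C[C@H]1[C@@H](Cl)C[C@@H]2[C@@H](O[Si](C)(C)C(C)(C)C)C[C@H]([C@@H](Br)CC)[O+]12.Cl[Sb-](Cl)(Cl)(Cl)(Cl)Cl | intermediate
24 | (2S,3S,5S,6S,8R)-8-[(1S)-1-bromopropyl]-3,5-dichloro-2-[(2E)-pent-2-en-4-yn-1-yl]-6-(TBSO)oxocane | C#C/C=C/C[C@@H]1O[C@@H]([C@@H](Br)CC)C[C@H](O[Si](C)(C)C(C)(C)C)[C@@H](Cl)C[C@@H]1Cl | intermediate
25 | (2S,3S,5S,6S,8R)-8-[(1S)-1-bromopropyl]-3,5-dichloro-2-[(2E)-pent-2-en-4-yn-1-yl]oxocan-6-ol (in situ) | C#C/C=C/C[C@@H]1O[C@@H]([C@@H](Br)CC)C[C@H](O)[C@@H](Cl)C[C@@H]1Cl | intermediate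
26 | (2S,3S,5S,6S,8R)-8-[(1S)-1-bromopropyl]-3,5-dichloro-2-[(2E)-pent-2-en-4-yn-1-yl]oxocan-6-yl acetate (CNP0251465.1) | C#C/C=C/C[C@@H]1O[C@@H]([C@@H](Br)CC)C[C@H](OC(C)=O)[C@@H](Cl)C[C@@H]1Cl | target

**Step count and risks**
Total step count: 13. Longest linear sequence: 9 steps (3, 4, 5, 6, 8, 10, 11, 12, 13 from cyclohexa-1,4-diene).

The three steps most likely to fail:

Step 12 (dichlorinative ring expansion). The Cl+ reagent or the SbCl5 by-product may attack the terminal enyne, chloride may add directly across the alkene, or chloride may open oxonium ion 23 at C6 or C12 instead of C9. The fallback removes the enyne from the key step, so the ring expansion runs on a substrate with a single alkene, as in the known bromonium version; it does not by itself fix the regiochemistry of chloride opening. It sets out from lactol-aldehyde 9 and comes back at oxocane 24. Wittig reaction of 9 with the ylide of purchased [2-(1,3-dioxolan-2-yl)ethyl]triphenylphosphonium bromide (NaHMDS, THF, −78 °C) gives the dioxolane lactol F1. Takai–Utimoto olefination with 15 gives the dioxolane dienol F2, and imidate 19 with TfOH gives the dioxolane DCB ether F3. TBCO gives the dioxolane bromo-oxolane F4, and CDSC gives the dioxolane dichloro-oxocane F5. TsOH in wet acetone frees the oxocane aldehyde F6, and (triphenylphosphoranylidene)acetaldehyde in toluene gives the (E)-enal F7. Colvin homologation (TMSCHN2, LDA, THF, −78 °C) then gives 24.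

Step 11 (debenzylative bromoetherification). Br+ may be consumed at the skipped 6Z-alkene, or the cis selectivity may be lower with Br+ than in the iodo precedent. The fallback runs the same cyclisation on a substrate that holds only the 12E-alkene and adds the left-hand chain afterwards. It sets out from silyl ether 8 and comes back at oxolane 22. Ozonolysis of 8 with NaBH4 work-up gives the triol F8. 2,6-Dichlorobenzaldehyde dimethyl acetal with CSA gives the six-membered O7/O9 acetal alcohol F9, leaving C12–OH free. Dess–Martin oxidation gives the acetal aldehyde F10, and Julia–Kocienski olefination (1-phenyl-5-(propylsulfonyl)-1H-tetrazole, KHMDS, DME, −60 °C) gives the (E)-alkene acetal F11. DIBAL-H opens the acetal to the secondary DCB ether with a free primary alcohol, the DCB ether alcohol F12. TBCO gives the bromo-oxolane alcohol F13, and Dess–Martin oxidation gives the oxolane aldehyde F14. Wittig reaction with ylide 10 gives 22.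

Step 8 (Takai–Utimoto olefination on a lactol). The lactol may react sluggishly or give poor E/Z control. The fallback opens the lactol covalently and olefinates a free aldehyde with no alkoxide present. It sets out from lactol 11 and comes back at DCB ether 20. Propane-1,3-dithiol with BF3·OEt2 (CH2Cl2, −40 °C) gives the dithiane alcohol F15. Imidate 19 with TfOH gives the dithiane DCB ether F16, and MeI/CaCO3 in aqueous MeCN frees the DCB ether aldehyde F17. Julia–Kocienski olefination (1-phenyl-5-(propylsulfonyl)-1H-tetrazole, KHMDS, DME, −60 °C) gives 20.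

**Further compounds**
F1 | step 12 | (4S,5R)-4-(TBSO)-5-[(2Z)-4-(1,3-dioxolan-2-yl)but-2-en-1-yl]oxolan-2-ol | O1CCOC1C/C=C\C[C@H]1OC(O)C[C@@H]1O[Si](C)(C)C(C)(C)C
F2 | step 12 | (2Z,5R,6S,8E)-6-(TBSO)-1-(1,3-dioxolan-2-yl)undeca-2,8-dien-5-ol | O1CCOC1C/C=C\C[C@@H](O)[C@@H](O[Si](C)(C)C(C)(C)C)C/C=C/CC
F3 | step 12 | DCB ether of F2 at the C5 oxygen | O1CCOC1C/C=C\C[C@@H](OCc1c(Cl)cccc1Cl)[C@@H](O[Si](C)(C)C(C)(C)C)C/C=C/CC
F4 | step 12 | (2R,3S,5R)-5-[(1S)-1-bromopropyl]-3-(TBSO)-2-[(2Z)-4-(1,3-dioxolan-2-yl)but-2-en-1-yl]oxolane | O1CCOC1C/C=C\C[C@H]1O[C@@H]([C@@H](Br)CC)C[C@@H]1O[Si](C)(C)C(C)(C)C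
F5 | step 12 | (2S,3S,5S,6S,8R)-8-[(1S)-1-bromopropyl]-3,5-dichloro-2-(1,3-dioxolan-2-ylmethyl)-6-(TBSO)oxocane | O1CCOC1C[C@@H]1O[C@@H]([C@@H](Br)CC)C[C@H](O[Si](C)(C)C(C)(C)C)[C@@H](Cl)C[C@@H]1Cl
F6 | step 12 | 2-[(2S,3S,5S,6S,8R)-8-[(1S)-1-bromopropyl]-3,5-dichloro-6-(TBSO)oxocan-2-yl]acetaldehyde | O=CC[C@@H]1O[C@@H]([C@@H](Br)CC)C[C@H](O[Si](C)(C)C(C)(C)C)[C@@H](Cl)C[C@@H]1Cl
F7 | step 12 | (2E)-4-[(2S,3S,5S,6S,8R)-8-[(1S)-1-bromopropyl]-3,5-dichloro-6-(TBSO)oxocan-2-yl]but-2-enal | O=C/C=C/C[C@@H]1O[C@@H]([C@@H](Br)CC)C[C@H](O[Si](C)(C)C(C)(C)C)[C@@H](Cl)C[C@@H]1Cl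
F8 | step 11 | (3R,4S)-4-(TBSO)hexane-1,3,6-triol | OCC[C@@H](O)[C@@H](O[Si](C)(C)C(C)(C)C)CCO
F9 | step 11 | (3S)-3-(TBSO)-3-[(4R)-2-(2,6-dichlorophenyl)-1,3-dioxan-4-yl]propan-1-ol (2,4-cis acetal) | OCC[C@H](O[Si](C)(C)C(C)(C)C)[C@H]1CCO[C@@H](c2c(Cl)cccc2Cl)O1
F10 | step 11 | (3S)-3-(TBSO)-3-[(4R)-2-(2,6-dichlorophenyl)-1,3-dioxan-4-yl]propanal (2,4-cis acetal) | O=CC[C@H](O[Si](C)(C)C(C)(C)C)[C@H]1CCO[C@@H](c2c(Cl)cccc2Cl)O1
F11 | step 11 | (4R)-4-[(1S,3E)-1-(TBSO)hex-3-en-1-yl]-2-(2,6-dichlorophenyl)-1,3-dioxane (2,4-cis acetal) | CC/C=C/C[C@H](O[Si](C)(C)C(C)(C)C)[C@H]1CCO[C@@H](c2c(Cl)cccc2Cl)O1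
F12 | step 11 | (3R,4S,6E)-3-(DCB-oxy)-4-(TBSO)non-6-en-1-ol | OCC[C@@H](OCc1c(Cl)cccc1Cl)[C@@H](O[Si](C)(C)C(C)(C)C)C/C=C/CC
F13 | step 11 | 2-[(2R,3S,5R)-5-[(1S)-1-bromopropyl]-3-(TBSO)oxolan-2-yl]ethan-1-ol | OCC[C@H]1O[C@@H]([C@@H](Br)CC)C[C@@H]1O[Si](C)(C)C(C)(C)C
F14 | step 11 | 2-[(2R,3S,5R)-5-[(1S)-1-bromopropyl]-3-(TBSO)oxolan-2-yl]acetaldehyde | O=CC[C@H]1O[C@@H]([C@@H](Br)CC)C[C@@H]1O[Si](C)(C)C(C)(C)C
F15 | step 8 | (2S,3R,5Z,8E)-1-(1,3-dithian-2-yl)-2-(TBSO)undeca-5,8-dien-10-yn-3-ol | C#C/C=C/C/C=C\C[C@@H](O)[C@@H](O[Si](C)(C)C(C)(C)C)CC1SCCCS1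
F16 | step 8 | DCB ether of F15 at the C3 oxygen | C#C/C=C/C/C=C\C[C@@H](OCc1c(Cl)cccc1Cl)[C@@H](O[Si](C)(C)C(C)(C)C)CC1SCCCS1
F17 | step 8 | (3S,4R,6Z,9E)-4-(DCB-oxy)-3-(TBSO)dodeca-6,9-dien-11-ynal | C#C/C=C/C/C=C\C[C@@H](OCc1c(Cl)cccc1Cl)[C@@H](O[Si](C)(C)C(C)(C)C)CC=O
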